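**Plan**

1. Numbering: ring C1 (C=O), C2 (N), C3, C4 (carbinol), C5/C6 (epoxide); lower chain C7–C13 counted outward from C4. The retrosynthesis cuts C8–C9 first, then the enamide N–C2 bond, then C4–C7, and finally traces the C2=C3 enone back to a cyclopentadiene Diels–Alder adduct of benzoquinone monoketal.
2. Enabling feature: the C9=C10–C11=C12–C13(=O)N dienamide is the conrotatory 4π ring-opened form of a trans-3,4-disubstituted cyclobutene with C9 and C12 as its sp3 carbons. C8–C9 is therefore made as an sp2–sp3 bond to a strained four-membered ring, which then opens to the (E,E)-diene.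
3. Forward: enantioselective Diels–Alder reaction, convex-face epoxidation, convex-face alkynylation, deketalisation, retro-Diels–Alder, α-iodination, copper-catalysed amidation with the upper trienamide, alkyne to (E)-vinylstannane, then coupling with the chlorocyclobutene amide of the aminocyclopentenone and ring opening as the last step.
4. Stereochemistry: catalysis sets only the two temporary ring-fusion centres. The folded tricycle relays them to C5/C6 and C4 because both reagents arrive on the convex face, which puts the C4 side chain syn and the C4 hydroxyl anti to the epoxide oxygen (4S,5S,6R, as in the target SMILES). The cycloreversion then erases the relay centres.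
5. Alkene geometry: Wittig and Horner–Wadsworth–Emmons reactions (upper chain), syn-hydrostannation (C7=C8), outward torquoselectivity of the cyclobutene opening (C9=C10, C11=C12).

Key step: step 17

Remark: the sense of induction of the titanium–binaphthol catalyst in step 1 is not presumed, so the antipode of 1,1′-bi-2-naphthol that gives 3 as drawn is fixed by a pilot run; 21, 22, 26 and 27 are racemic and 28 is a diastereomer pair, which is immaterial because the cyclobutene stereocentres vanish in step 17; the CIP label of the carbinol carbon changes from R (9, 10, 17–19) to S (28, 29) through priority rules only.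

**Route**

Step 1
Reactants: 1 4,4-dimethoxycyclohexa-2,5-dien-1-one; 2 cyclopentadiene
Product: 3 (1S,4R,4aS,8aR)-8,8-dimethoxy-1,4,4a,8a-tetrahydro-1,4-methanonaphthalen-5(8H)-one (endo adduct)
Conditions: TiCl2(O-i-Pr)2 (10 mol%), 1,1′-bi-2-naphthol (one antipode, 10 mol%), 4 Å MS, CH2Cl2, −30 °C
Reagents that add atoms: none
Why: Enantioselective Diels–Alder reaction of a quinone monoketal under a chiral binaphthol–titanium Lewis acid, which should discriminate the enantiotopic C=C faces of 1 and give the endo, cis-fused adduct whose two ring-fusion stereocentres carry all later stereochemical information.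

Step 2
Reactants: 3 Diels–Alder adduct
Product: 4 6,7-epoxy-8,8-dimethoxy-1,4,4a,6,7,8a-hexahydro-1,4-methanonaphthalen-5(8H)-one (epoxide oxygen on the convex face)
Conditions: t-BuOOH (decane), DBU, CH2Cl2, 0 → 23 °C
Reagents that add atoms: tert-butyl hydroperoxide, CC(C)(C)OO
Why: Weitz–Scheffer-type nucleophilic epoxidation of the only remaining enone, in which the hydroperoxide anion should attack the open convex face of the folded endo tricycle, so that both epoxide stereocentres (later C5 and C6) are set by substrate control anti to the norbornene unit.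

Step 3
Reactants: 4 epoxy ketone; 5 ethynyltrimethylsilane
Product: 7 6,7-epoxy-8,8-dimethoxy-5-[(trimethylsilyl)ethynyl]-1,4,4a,5,6,7,8,8a-octahydro-1,4-methanonaphthalen-5-ol (alkynyl syn and hydroxyl anti to the epoxide oxygen), via lithium (trimethylsilyl)acetylide 6 (not isolated)
Conditions: n-BuLi, THF, −78 °C; then 4, −78 °C; AcOH quench at −78 °C
Reagents that add atoms: none
Why: 1,2-Addition of the lithium acetylide to the ketone, again from the convex face because the concave face is screened by the norbornene bridge, should place the alkynyl group syn and the new hydroxyl anti to the epoxide oxygen (later C4), the cold acidic quench preventing Payne rearrangement of the alkoxide.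

Step 4
Reactants: 7 tertiary propargylic alcohol ketal
Product: 8 6,7-epoxy-5-hydroxy-5-[(trimethylsilyl)ethynyl]-1,4,4a,5,6,7-hexahydro-1,4-methanonaphthalen-8(8aH)-one
Conditions: 10% aq. oxalic acid on SiO2, CH2Cl2, 23 °C
Reagents that add atoms: water, O
Why: Mild acid-catalysed hydrolysis of the dimethyl ketal to the ketone, under which the tertiary propargylic alcohol should not ionise and the epoxide should survive.

Step 5
Reactants: 8 tricyclic hydroxy epoxy ketone
Product: 9 (1R,5R,6S)-5-hydroxy-5-[(trimethylsilyl)ethynyl]-7-oxabicyclo[4.1.0]hept-3-en-2-one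
Conditions: flash vacuum pyrolysis, 450 °C, 0.01 mbar
Reagents that add atoms: none
Why: Thermal retro-Diels–Alder cycloreversion, a standard unmasking for cyclopentadiene adducts of epoxyquinols, should expel cyclopentadiene and unveil the C2=C3 enone, removing the temporary ring and its two relay stereocentres while C4, C5 and C6 stay untouched.

Step 6
Reactants: 9 epoxy hydroxy enone
Product: 10 (1R,5R,6S)-5-hydroxy-3-iodo-5-[(trimethylsilyl)ethynyl]-7-oxabicyclo[4.1.0]hept-3-en-2-one
Conditions: I2, pyridine/CH2Cl2, 0 → 23 °C
Reagents that add atoms: iodine, II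
Why: Pyridine-mediated α-iodination of the enone (conjugate addition of pyridine, iodination of the enolate, elimination) should functionalise C2, the only enone α-position, and leave the silylalkyne alone.

Step 7
Reactants: 11 4-methylpentanal; 12 (triphenylphosphoranylidene)acetaldehyde
Product: 13 (E)-6-methylhept-2-enal
Conditions: toluene, 80 °C
Reagents that add atoms: none
Why: Wittig reaction with the stabilised formyl ylide, which should give the (E)-enal.

Step 8
Reactants: 13 (E)-6-methylhept-2-enal; 14 triethyl 4-phosphonocrotonate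
Product: 15 ethyl (2E,4E,6E)-10-methylundeca-2,4,6-trienoate
Conditions: LiN(SiMe3)2, THF, −78 → 0 °C
Reagents that add atoms: none
Why: Vinylogous Horner–Wadsworth–Emmons olefination, which should form the new C4=C5 double bond with E geometry and deliver the all-E trienoate.

Step 9
Reactants: 15 ethyl trienoate
Product: 16 (2E,4E,6E)-10-methylundeca-2,4,6-trienamide
Conditions: AlMe3, NH4Cl, toluene, 0 → 50 °C; aq. HCl work-up
Reagents that add atoms: ammonium chloride, [NH4+].[Cl-]
Why: Weinreb-type aminolysis of the ester by the aluminium amide formed from AlMe3 and NH4Cl should give the primary amide without conjugate addition to the triene.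

Step 10
Reactants: 10 2-iodoenone; 16 trienamide
Product: 17 (2E,4E,6E)-N-[(1R,5R,6S)-5-hydroxy-2-oxo-5-[(trimethylsilyl)ethynyl]-7-oxabicyclo[4.1.0]hept-3-en-3-yl]-10-methylundeca-2,4,6-trienamide
Conditions: CuI (10 mol%), MeNHCH2CH2NHMe (20 mol%), Cs2CO3, THF, 50 °C
Reagents that add atoms: none
Why: Goldberg-type copper-catalysed C–N coupling of the 2-iodoenone with the primary amide should give the enamide with the C2=C3 bond in place, the carbonate base in THF being too weak to deprotonate the tertiary alcohol or open the epoxide.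

Step 11
Reactants: 17 silylalkyne enamide
Product: 18 (2E,4E,6E)-N-[(1R,5R,6S)-5-ethynyl-5-hydroxy-2-oxo-7-oxabicyclo[4.1.0]hept-3-en-3-yl]-10-methylundeca-2,4,6-trienamide
Conditions: AgNO3 (10 mol%), acetone/H2O, 23 °C
Reagents that add atoms: none
Why: Silver-catalysed protodesilylation of the alkynylsilane under neutral conditions, chosen to avoid alkoxide formation and hence Payne rearrangement of the anti-hydroxy epoxide.

Step 12
Reactants: 18 terminal alkyne
Product: 19 (2E,4E,6E)-N-[(1R,5R,6S)-5-hydroxy-2-oxo-5-[(E)-2-(tributylstannyl)ethenyl]-7-oxabicyclo[4.1.0]hept-3-en-3-yl]-10-methylundeca-2,4,6-trienamide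
Conditions: Bu3SnH (slow addition), PdCl2(PPh3)2 (3 mol%), THF, 0 °C
Reagents that add atoms: tributyltin hydride, CCCC[SnH](CCCC)CCCC
Why: Palladium-catalysed syn-hydrostannation of the terminal alkyne, in which the quaternary propargylic carbon should direct tin to the terminal carbon and so give the (E)-vinylstannane, the alkyne reacting much faster than the enone or the trienamide is reduced.

Step 13
Reactants: 20 2H-pyran-2-one
Product: 22 cis-4-chlorocyclobut-2-ene-1-carboxylic acid (racemic), via 2-oxabicyclo[2.2.0]hex-5-en-3-one 21 (not isolated)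
Conditions: hν (300 nm), Et2O, flow, −10 °C; then HCl (4 M in dioxane), 0 °C
Reagents that add atoms: hydrogen chloride, Cl
Why: Photochemical 4π electrocyclisation of 2-pyranone to the strained bicyclic lactone followed by acid-induced opening of its allylic C–O bond by chloride should give the racemic cis-chloro acid, the lactone being handled in solution only.

Step 14
Reactants: 23 cyclopentane-1,3-dione
Product: 24 2-(hydroxyimino)cyclopentane-1,3-dione
Conditions: NaNO2, aq. HCl, 0 °C
Reagents that add atoms: sodium nitrite, [Na+].[O-]N=O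
Why: Nitrosation of the doubly activated methylene of the 1,3-dione, which should give the 2-oxime.

Step 15
Reactants: 24 2-(hydroxyimino)cyclopentane-1,3-dione
Product: 25 2-amino-3-hydroxycyclopent-2-en-1-one hydrochloride
Conditions: H2 (3 bar), Pd/C, HCl, EtOH, 23 °C
Reagents that add atoms: hydrogen chloride, Cl
Why: Catalytic hydrogenation of the oxime to the primary amine, trapped as its hydrochloride (enol form) to prevent self-condensation.

Step 16
Reactants: 22 cis-4-chlorocyclobut-2-ene-1-carboxylic acid; 25 2-amino-3-hydroxycyclopent-2-en-1-one hydrochloride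
Product: 27 cis-4-chloro-N-(2-hydroxy-5-oxocyclopent-1-en-1-yl)cyclobut-2-ene-1-carboxamide (racemic), via cis-4-chlorocyclobut-2-ene-1-carbonyl chloride 26 (not isolated)
Conditions: (COCl)2, DMF (cat.), CH2Cl2, 0 °C; then 25, pyridine, 0 → 23 °C
Reagents that add atoms: none
Why: Amide formation via the acid chloride, in which any O-acylated enol should rearrange to the more stable N-acyl compound and the weak base pyridine should neither epimerise nor eliminate the allylic chloride.

Step 17
Reactants: 19 (E)-vinylstannane; 27 cis-4-chlorocyclobutene carboxamide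
Product: 29 (2E,4E,6E)-N-[(1R,5S,6S)-5-hydroxy-5-[(1E,3E,5E)-7-[(2-hydroxy-5-oxocyclopent-1-en-1-yl)amino]-7-oxohepta-1,3,5-trien-1-yl]-2-oxo-7-oxabicyclo[4.1.0]hept-3-en-3-yl]-10-methylundeca-2,4,6-trienamide (CNP0304685.4), via trans-4-alkenylcyclobut-2-ene-1-carboxamide 28 (not isolated)
Conditions: PdCl2(MeCN)2 (5 mol%), DMF, 23 °C, dark, until 27 is consumed; then 40 °C
Reagents that add atoms: none
Why: Proposed new method: zerovalent palladium (formed in situ from the divalent palladium precatalyst and the stannane) should ionise the allylic C–Cl bond of 27 with inversion to a cyclobutenyl–palladium species with the metal anti to the carboxamide, and transmetalation with 19 followed by reductive elimination with retention then forges C8–C9 as an sp2–sp3 bond to give trans-cyclobutene 28, whose thermally allowed conrotatory 4π electrocyclic ring opening (driven by release of roughly 30 kcal/mol of ring strain and by formation of the conjugated trienamide) delivers 29 in the same flask. The closest known reaction types are the allyl–alkenyl Stille coupling and the palladium-catalysed allylic substitution of 4-chlorocyclobut-2-ene-1-carboxylic acid derivatives by malonates or dialkylzinc reagents followed by electrocyclic opening to dienoates; an alkenylstannane has not been shown as the nucleophile on this substrate class. No ring is closed: the four-membered ring is a temporary ring that is opened, and both termini of its allyl unit lead to the same constitution, so regiochemistry is not an issue. The two sp3 stereocentres of 28 are transient; the new stereo-elements are the C9=C10 and C11=C12 double bonds, both E because in a trans-3,4-disubstituted cyclobutene both substituents rotate outward (torquoselectivity), while C7=C8 keeps the E geometry of the stannane. The selectivity needed is trans over cis coupling (a cis-cyclobutene would open to a 2Z,4E-dienamide), and it is secured by the inversion/retention sequence with palladium on the face away from the carboxamide. Neutral, base-free conditions near room temperature should spare the acidic enol of the aminocyclopentenone unit, the epoxide, the free tertiary alcohol and both polyene chains.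

**Compound list**

1 | 4,4-dimethoxycyclohexa-2,5-dien-1-one | COC1(OC)C=CC(=O)C=C1 | starting material
2 | cyclopentadiene (freshly cracked from commercial dicyclopentadiene) | C1=CCC=C1 | starting material
3 | (1S,4R,4aS,8aR)-8,8-dimethoxy-1,4,4a,8a-tetrahydro-1,4-methanonaphthalen-5(8H)-one, endo adduct | O=C1C=CC(OC)(OC)[C@H]2[C@@H]1[C@H]1C=C[C@@H]2C1 | intermediate
4 | 6,7-epoxy-8,8-dimethoxy-1,4,4a,6,7,8a-hexahydro-1,4-methanonaphthalen-5(8H)-one, epoxide on the convex face | O=C1[C@H]3O[C@H]3C(OC)(OC)[C@H]2[C@@H]1[C@H]1C=C[C@@H]2C1 | intermediate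
5 | ethynyltrimethylsilane | C#C[Si](C)(C)C | starting material
6 | lithium (trimethylsilyl)acetylide | [Li]C#C[Si](C)(C)C | intermediate
7 | 6,7-epoxy-8,8-dimethoxy-5-[(trimethylsilyl)ethynyl]-1,4,4a,5,6,7,8,8a-octahydro-1,4-methanonaphthalen-5-ol, alkynyl syn and hydroxyl anti to the epoxide oxygen | O[C@]1(C#C[Si](C)(C)C)[C@H]3O[C@H]3C(OC)(OC)[C@H]2[C@@H]1[C@H]1C=C[C@@H]2C1 | intermediate
8 | 6,7-epoxy-5-hydroxy-5-[(trimethylsilyl)ethynyl]-1,4,4a,5,6,7-hexahydro-1,4-methanonaphthalen-8(8aH)-one, same configuration as 7 | O[C@]1(C#C[Si](C)(C)C)[C@H]3O[C@H]3C(=O)[C@H]2[C@@H]1[C@H]1C=C[C@@H]2C1 | intermediate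
9 | (1R,5R,6S)-5-hydroxy-5-[(trimethylsilyl)ethynyl]-7-oxabicyclo[4.1.0]hept-3-en-2-one | O[C@]1(C#C[Si](C)(C)C)[C@H]2O[C@H]2C(=O)C=C1 | intermediate
10 | (1R,5R,6S)-5-hydroxy-3-iodo-5-[(trimethylsilyl)ethynyl]-7-oxabicyclo[4.1.0]hept-3-en-2-one | O[C@]1(C#C[Si](C)(C)C)[C@H]2O[C@H]2C(=O)C(I)=C1 | intermediate
11 | 4-methylpentanal | CC(C)CCC=O | starting material
12 | (triphenylphosphoranylidene)acetaldehyde | O=CC=P(c1ccccc1)(c1ccccc1)c1ccccc1 | starting material
13 | (E)-6-methylhept-2-enal | CC(C)CC/C=C/C=O | intermediate
14 | triethyl 4-phosphonocrotonate | CCOC(=O)/C=C/CP(=O)(OCC)OCC | starting material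
15 | ethyl (2E,4E,6E)-10-methylundeca-2,4,6-trienoate | CC(C)CC/C=C/C=C/C=C/C(=O)OCC | intermediate
16 | (2E,4E,6E)-10-methylundeca-2,4,6-trienamide | CC(C)CC/C=C/C=C/C=C/C(N)=O | intermediate
17 | (2E,4E,6E)-N-[(1R,5R,6S)-5-hydroxy-2-oxo-5-[(trimethylsilyl)ethynyl]-7-oxabicyclo[4.1.0]hept-3-en-3-yl]-10-methylundeca-2,4,6-trienamide | CC(C)CC/C=C/C=C/C=C/C(=O)NC1=C[C@@](O)(C#C[Si](C)(C)C)[C@H]2O[C@H]2C1=O | intermediate
18 | (2E,4E,6E)-N-[(1R,5R,6S)-5-ethynyl-5-hydroxy-2-oxo-7-oxabicyclo[4.1.0]hept-3-en-3-yl]-10-methylundeca-2,4,6-trienamide | CC(C)CC/C=C/C=C/C=C/C(=O)NC1=C[C@@](O)(C#C)[C@H]2O[C@H]2C1=O | intermediate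
19 | (2E,4E,6E)-N-[(1R,5R,6S)-5-hydroxy-2-oxo-5-[(E)-2-(tributylstannyl)ethenyl]-7-oxabicyclo[4.1.0]hept-3-en-3-yl]-10-methylundeca-2,4,6-trienamide | CC(C)CC/C=C/C=C/C=C/C(=O)NC1=C[C@@](O)(/C=C/[Sn](CCCC)(CCCC)CCCC)[C@H]2O[C@H]2C1=O | intermediate
20 | 2H-pyran-2-one | O=C1C=CC=CO1 | starting material
21 | 2-oxabicyclo[2.2.0]hex-5-en-3-one (racemic, cis-fused; one enantiomer drawn) | O=C1O[C@@H]2C=C[C@H]12 | intermediate
22 | cis-4-chlorocyclobut-2-ene-1-carboxylic acid (racemic; one enantiomer drawn) | OC(=O)[C@@H]1C=C[C@@H]1Cl | intermediate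
23 | cyclopentane-1,3-dione | O=C1CCC(=O)C1 | starting material
24 | 2-(hydroxyimino)cyclopentane-1,3-dione | O=C1CCC(=O)C1=NO | intermediate
25 | 2-amino-3-hydroxycyclopent-2-en-1-one hydrochloride | Cl.NC1=C(O)CCC1=O | intermediate
26 | cis-4-chlorocyclobut-2-ene-1-carbonyl chloride (racemic; one enantiomer drawn) | ClC(=O)[C@@H]1C=C[C@@H]1Cl | intermediate
27 | cis-4-chloro-N-(2-hydroxy-5-oxocyclopent-1-en-1-yl)cyclobut-2-ene-1-carboxamide (racemic; one enantiomer drawn) | O=C(NC1=C(O)CCC1=O)[C@@H]1C=C[C@@H]1Cl | intermediate
28 | (2E,4E,6E)-N-[(1R,5S,6S)-5-hydroxy-5-[(E)-2-[trans-4-[(2-hydroxy-5-oxocyclopent-1-en-1-yl)carbamoyl]cyclobut-2-en-1-yl]ethenyl]-2-oxo-7-oxabicyclo[4.1.0]hept-3-en-3-yl]-10-methylundeca-2,4,6-trienamide (pair of trans diastereomers; one drawn) | CC(C)CC/C=C/C=C/C=C/C(=O)NC1=C[C@@](O)(/C=C/[C@@H]3C=C[C@H]3C(=O)NC3=C(O)CCC3=O)[C@H]2O[C@H]2C1=O | intermediate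
29 | (2E,4E,6E)-N-[(1R,5S,6S)-5-hydroxy-5-[(1E,3E,5E)-7-[(2-hydroxy-5-oxocyclopent-1-en-1-yl)amino]-7-oxohepta-1,3,5-trien-1-yl]-2-oxo-7-oxabicyclo[4.1.0]hept-3-en-3-yl]-10-methylundeca-2,4,6-trienamide (CNP0304685.4) | CC(C)CC/C=C/C=C/C=C/C(=O)NC1=C[C@@](O)(/C=C/C=C/C=C/C(=O)NC2=C(O)CCC2=O)[C@H]2O[C@H]2C1=O | target

**Step count and risks**

Total step count: 17. Longest linear sequence: 10 steps (steps 1–6, 10–12 and 17).

Steps most likely to fail:

Step 17 (new method). The cyclobutenyl–palladium intermediate may epimerise to the face syn to the carboxamide before a slow transmetalation, which would lead to cis coupling and a Z double bond after ring opening. The allyl–palladium intermediate may also be captured by the enol oxygen of the aminocyclopentenone, or 19 may undergo protodestannylation. The fallback uses known chemistry, sets out from 19 and 25 and returns at 29; it builds the diene with fixed geometry before the coupling. Commercial glutaconaldehyde potassium salt is brominated (PPh3, Br2, CH2Cl2) to (2E,4E)-5-bromopenta-2,4-dienal F1. This is oxidised (NaClO2, NaH2PO4, 2-methylbut-2-ene, t-BuOH/H2O) to (2E,4E)-5-bromopenta-2,4-dienoic acid F2 and condensed with 25 (EDC·HCl, HOBt, N-methylmorpholine, DMF) to (2E,4E)-5-bromo-N-(2-hydroxy-5-oxocyclopent-1-en-1-yl)penta-2,4-dienamide F3. Alkenyl–alkenyl Stille coupling of F3 with 19 (PdCl2(MeCN)2, DMF, 23 °C) should give 29 directly.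

Step 12. The enone or the trienamide may suffer conjugate reduction by the tin hydride and palladium hydride species, or tin may be delivered to the internal alkyne carbon. The fallback sets out from 18 and returns at 28 (and hence 29); it replaces hydrostannation by hydroboration. Dicyclohexylborane-catalysed hydroboration of 18 with pinacolborane should give (2E,4E,6E)-N-[(1R,5S,6S)-5-hydroxy-2-oxo-5-[(E)-2-(4,4,5,5-tetramethyl-1,3,2-dioxaborolan-2-yl)ethenyl]-7-oxabicyclo[4.1.0]hept-3-en-3-yl]-10-methylundeca-2,4,6-trienamide F4. F4 is joined to 27 by a Suzuki–Miyaura coupling of the allylic chloride (Pd(PPh3)4, K3PO4, THF/H2O, 23 °C) to give 28, which opens to 29 as in step 17.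

Step 1. The enantioselectivity may be insufficient, or the Lewis acid may ionise the dimethyl ketal. The fallback sets out from 1 and 2 and returns at 4; it inverts the order of the two events so that catalysis sets the epoxide. Asymmetric phase-transfer epoxidation of one C=C bond of 1 (t-BuOOH, NaOH, toluene, N-benzylcinchoninium or N-benzylcinchonidinium chloride, whichever is required for the drawn epoxide) gives (1S,6R)-5,5-dimethoxy-7-oxabicyclo[4.1.0]hept-3-en-2-one F5. An uncatalysed Diels–Alder reaction of F5 with 2 (toluene, 23–60 °C), anti to the epoxide oxygen and endo, should then give 4.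

Further compounds
F1 | step 17 | (2E,4E)-5-bromopenta-2,4-dienal | O=C/C=C/C=C/Br
F2 | step 17 | (2E,4E)-5-bromopenta-2,4-dienoic acid | OC(=O)/C=C/C=C/Br
F3 | step 17 | (2E,4E)-5-bromo-N-(2-hydroxy-5-oxocyclopent-1-en-1-yl)penta-2,4-dienamide | O=C(/C=C/C=C/Br)NC1=C(O)CCC1=O
F4 | step 12 | (2E,4E,6E)-N-[(1R,5S,6S)-5-hydroxy-2-oxo-5-[(E)-2-(4,4,5,5-tetramethyl-1,3,2-dioxaborolan-2-yl)ethenyl]-7-oxabicyclo[4.1.0]hept-3-en-3-yl]-10-methylundeca-2,4,6-trienamide | CC(C)CC/C=C/C=C/C=C/C(=O)NC1=C[C@@](O)(/C=C/B2OC(C)(C)C(C)(C)O2)[C@H]2O[C@H]2C1=O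
F5 | step 1 | (1S,6R)-5,5-dimethoxy-7-oxabicyclo[4.1.0]hept-3-en-2-one | O=C1C=CC(OC)(OC)[C@@H]2O[C@H]12
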